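**Retrosynthetic overview**
1. Target 18 ⇐ α-iodoenone 17 (Stille allylation at C3) ⇐ enone 16 (α-iodination) ⇐ carbinol 15 (oxidation at C2).
2. C1–C2 is cut as an intramolecular aldol of the δ-lactone enolate of 14 onto its (Z)-enal. This last ring closure makes the seven-membered carbocycle and with it the 6-oxabicyclo[3.2.2]nonene.
3. 14 ⇐ 13 by acid ketal exchange: the spiro 2-acyloxy-5-methoxy-2,5-dihydrofuran hides the C2 aldehyde and the C5 ketal and keeps C3=C4 cis.
4. Key: 13 ⇐ furyl acid 11 + methanol by bromide-mediated anodic oxidation. The strategy rests on the unit C5(OMe)(O6)–C4=C3–C2(=O) of the seven-membered ring, a cis-but-2-ene with a ketal carbon at one end and a ketone carbon at the other, which is a 2-substituted furan oxidised at both α-carbons (C5 and C2). The C7 carboxylate takes C5, so the δ-lactone ring O6–C7–C1–C8–C9–C5 closes before the carbocycle.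
5. 11 ⇐ propanal + arylidene malonate 3 (enamine Michael addition sets C8 and C9), then furan annulation of the aldehyde with 3,3-diethoxypropyne, hydrolysis and decarboxylation. Ring order: furan, δ-lactone (spiro to the dihydrofuran), carbocycle.

Key step: step 6

Remark: atom numbers in the Why lines are those of the target (C1 bridgehead CH, C2 ketone, C3 allyl-bearing, C4, C5 ketal bridgehead, O6, C7 lactone carbonyl, C8 aryl-bearing, C9 methyl-bearing); Ar = 3,4,5-trimethoxyphenyl.
Assumption: the arylidene malonate is taken to meet the enamine of the (S)-diarylprolinol silyl ether with the same facial sense as β-nitrostyrenes (syn adduct, R at the aldehyde α-carbon); if the sense is opposite, the (R)-catalyst is used.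
Assumption: the two configurations of the mixed ketal carbon formed in step 7 are taken to interconvert under the acid used there and to be separable on buffered silica; no preference for the configuration needed is claimed.

**Route**

Step 1
Reactants: 1 3,4,5-trimethoxybenzaldehyde; 2 dimethyl malonate
Product: 3 dimethyl 2-[(3,4,5-trimethoxyphenyl)methylidene]propanedioate
Conditions: piperidine (0.1 equiv), AcOH (0.1 equiv), toluene, reflux, Dean–Stark
Reagents that add atoms: none
Why: Knoevenagel condensation driven by azeotropic removal of water; the symmetrical malonate leaves no alkene geometry and no stereocentre to control.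

Step 2
Reactants: 3 arylidene malonate; 4 propanal
Product: 5 dimethyl 2-[(1R,2R)-2-methyl-3-oxo-1-(3,4,5-trimethoxyphenyl)propyl]propanedioate
Conditions: (S)-α,α-diphenylprolinol trimethylsilyl ether (20 mol %), PhCO2H (20 mol %), propanal (4 equiv), CHCl3, 4 °C
Reagents that add atoms: none
Why: Enamine-catalysed Michael addition of an aldehyde to an arylidene malonate (Hayashi–Jørgensen catalysis), in which the shielded face of the (E)-enamine sets the methyl-bearing centre (C9) and the acyclic synclinal transition state gives the syn adduct and so sets the aryl-bearing centre (C8).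

Step 3
Reactants: 5 aldehyde; 6 3,3-diethoxyprop-1-yne
Product: 7 dimethyl 2-[(1R,2R)-6,6-diethoxy-3-hydroxy-2-methyl-1-(3,4,5-trimethoxyphenyl)hex-4-yn-1-yl]propanedioate (both carbinol epimers)
Conditions: 6 (2.3 equiv), n-BuLi (2.2 equiv), THF, −78 °C; then 5, −78 °C; AcOH quench at −78 °C
Reagents that add atoms: none
Why: 1,2-Addition of a lithium acetylide to the aldehyde; the first equivalent converts the malonate into its enolate and so shields the esters, addition at −78 °C with a cold quench should spare the aldehyde α-centre, and the new carbinol centre disappears on aromatisation.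

Step 4
Reactants: 7 propargylic alcohol
Product: 9 dimethyl 2-[(1R,2R)-2-(furan-2-yl)-1-(3,4,5-trimethoxyphenyl)propyl]propanedioate, via (Z)-hydroxy-enal acetal 8 (not isolated)
Conditions: H2 (1 atm), Pd/CaCO3 poisoned with Pb(OAc)2, quinoline, EtOAc, rt; filter; then TsOH·H2O (5 mol %), CH2Cl2, 0 °C
Reagents that add atoms: none
Why: Lindlar cis-semihydrogenation followed by acid-catalysed cyclodehydration of the (Z)-4-hydroxy-2-enal acetal (hydroxyl attack at the acetal carbon, loss of two ethanol), a standard route to 2-substituted furans that touches neither chain stereocentre.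

Step 5
Reactants: 9 furyl malonate
Product: 11 (3S,4R)-4-(furan-2-yl)-3-(3,4,5-trimethoxyphenyl)pentanoic acid, via malonic diacid 10 (not isolated)
Conditions: LiOH (5 equiv), THF/MeOH/H2O, 45 °C; 1 M HCl to pH 2 at 0 °C, extract; then pyridine, 100 °C
Reagents that add atoms: lithium hydroxide, [Li+].[OH-]
Why: Saponification and thermal decarboxylation of the malonic acid; neither stereocentre is α to a carbonyl group, so both persist (the descriptor of the aryl-bearing carbon changes only through the priority rules).

Step 6
Reactants: 11 furyl acid; 12 methanol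
Product: 13 (2R,5R,9S,10R)-2-methoxy-10-methyl-9-(3,4,5-trimethoxyphenyl)-1,6-dioxaspiro[4.5]dec-3-en-7-one
Conditions: undivided cell, graphite anode, Pt cathode, NaBr (0.3 equiv), 2,6-lutidine (1.1 equiv), MeOH, constant current 10 mA cm−2, 2.2 F mol−1, −10 °C
Reagents that add atoms: methanol (12), CO
Why: Bromide is oxidised at graphite to electrophilic bromine, which attacks the unsubstituted furan α-carbon (target C2); the furanium ion so formed is taken at the substituted α-carbon (target C5) by the tethered carboxylate, methanol then displaces the allylic bromide at C2, and the cathode reduces methanol to H2. The closest known reactions are the Clauson-Kaas anodic 2,5-dimethoxylation of furans and the oxidative spirolactonisation of 2-furylalkanoic acids. The δ-lactone closes by 6-exo attack of the carboxylate oxygen on the cationic furan carbon through a chair-like arrangement with aryl and methyl equatorial. The spiro carbon and the acetal carbon become stereocentres, the first biased by that chair and the second uncontrolled, so epimers at both are expected beside the isomer drawn and all are carried on; neither needs control, because the spiro carbon is re-set in step 7 and the acetal carbon becomes the aldehyde. The step needs the furan to be oxidised before the trimethoxyphenyl ring and the carboxylate, not methanol, to take C5; the mediator holds the anode at the bromide potential, where only the more nucleophilic furan is attacked, and 2,6-lutidine keeps the acid ionised so that ring closure outruns solvent capture.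

Step 7
Reactants: 13 spiro dihydrofuran lactone; 12 methanol
Product: 14 (4S,5R,6R)-6-methoxy-5-methyl-6-[(1Z)-3-oxoprop-1-en-1-yl]-4-(3,4,5-trimethoxyphenyl)oxan-2-one
Conditions: camphorsulfonic acid (5 mol %), MeOH (2 equiv), CH2Cl2, −20 → 0 °C; Et3N quench; chromatography on Et3N-deactivated silica, the fraction of opposite ketal configuration being returned to the same conditions
Reagents that add atoms: methanol (12), CO
Why: Acid-catalysed acetal exchange of a 2-acyloxy-5-methoxy-2,5-dihydrofuran, in which the furanoid C–O bond at the spiro carbon ionises, methanol is taken up there and the freed hemiacetal loses methanol to leave the aldehyde with the alkene still cis; the mixed acyloxy/methoxy ketal re-ionises under the acid, so its carbon is set under equilibrium control, and 14 (propenal arm cis to the methyl group, anti to the aryl group) is taken from that equilibrium by chromatography while the rest is returned to it.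

Step 8
Reactants: 14 methoxy-lactone (Z)-enal
Product: 15 (1R,5R,8R,9R)-2-hydroxy-5-methoxy-9-methyl-8-(3,4,5-trimethoxyphenyl)-6-oxabicyclo[3.2.2]non-3-en-7-one (both C2 carbinol epimers)
Conditions: LiN(SiMe3)2 (1.1 equiv), THF (0.01 M), −78 °C; AcOH quench at −78 °C
Reagents that add atoms: none
Why: Intramolecular aldol addition of the lithium lactone enolate to the non-enolisable (Z)-enal across the boat δ-lactone; the tether lets the aldehyde reach only the enolate face that carries the ketal arm, in 14 the face anti to the aryl group, so the ketal centre fixes bridgehead C1, and the carbinol centre is removed in step 9.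

Step 9
Reactants: 15 bicyclic carbinol
Product: 16 (1R,5R,8R,9R)-5-methoxy-9-methyl-8-(3,4,5-trimethoxyphenyl)-6-oxabicyclo[3.2.2]non-3-ene-2,7-dione
Conditions: Dess–Martin periodinane (1.5 equiv), NaHCO3, CH2Cl2, 0 °C → rt
Reagents that add atoms: none
Why: Dess–Martin oxidation of an allylic secondary alcohol to the enone; the C1 hydrogen between the two carbonyl groups sits at a bridgehead and cannot enolise, so C1 is safe.

Step 10
Reactants: 16 enone
Product: 17 (1R,5S,8R,9R)-3-iodo-5-methoxy-9-methyl-8-(3,4,5-trimethoxyphenyl)-6-oxabicyclo[3.2.2]non-3-ene-2,7-dione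
Conditions: I2 (2 equiv), pyridine/CH2Cl2 (1:1), rt
Reagents that add atoms: iodine, II
Why: Johnson α-iodination of an enone (conjugate addition of pyridine, iodination of the enolate, elimination); C3 is the only enone α-position and the pseudo-ester ketal tolerates the mild base.

Step 11
Reactants: 17 α-iodoenone
Product: 18 (1R,5S,8R,9R)-5-methoxy-9-methyl-3-(prop-2-en-1-yl)-8-(3,4,5-trimethoxyphenyl)-6-oxabicyclo[3.2.2]non-3-ene-2,7-dione (target)
Conditions: allyltributylstannane (1.5 equiv), Pd2(dba)3 (5 mol %), AsPh3 (20 mol %), CuI (10 mol %), NMP, 50 °C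
Reagents that add atoms: allyltributylstannane, C=CC[Sn](CCCC)(CCCC)CCCC
Why: Stille coupling of an α-iodoenone with an allylstannane under ligand-accelerated conditions (zerovalent palladium from Pd2(dba)3, AsPh3, CuI); the neutral medium leaves ketal, lactone and all four stereocentres untouched.

**Compound list**
1 | 3,4,5-trimethoxybenzaldehyde | COc1cc(C=O)cc(OC)c1OC | starting material
2 | dimethyl malonate | COC(=O)CC(=O)OC | starting material
3 | dimethyl 2-[(3,4,5-trimethoxyphenyl)methylidene]propanedioate | COC(=O)C(=Cc1cc(OC)c(OC)c(OC)c1)C(=O)OC | intermediate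
4 | propanal | CCC=O | starting material
5 | dimethyl 2-[(1R,2R)-2-methyl-3-oxo-1-(3,4,5-trimethoxyphenyl)propyl]propanedioate | COC(=O)C(C(=O)OC)[C@H](c1cc(OC)c(OC)c(OC)c1)[C@H](C=O)C | intermediate
6 | 3,3-diethoxyprop-1-yne | C#CC(OCC)OCC | starting material
7 | dimethyl 2-[(1R,2R)-6,6-diethoxy-3-hydroxy-2-methyl-1-(3,4,5-trimethoxyphenyl)hex-4-yn-1-yl]propanedioate (carbinol epimers) | COC(=O)C(C(=O)OC)[C@H](c1cc(OC)c(OC)c(OC)c1)[C@H](C(O)C#CC(OCC)OCC)C | intermediate
8 | dimethyl 2-[(1R,2R,4Z)-6,6-diethoxy-3-hydroxy-2-methyl-1-(3,4,5-trimethoxyphenyl)hex-4-en-1-yl]propanedioate (not isolated) | COC(=O)C(C(=O)OC)[C@H](c1cc(OC)c(OC)c(OC)c1)[C@H](C(O)/C=C\C(OCC)OCC)C | intermediate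
9 | dimethyl 2-[(1R,2R)-2-(furan-2-yl)-1-(3,4,5-trimethoxyphenyl)propyl]propanedioate | COC(=O)C(C(=O)OC)[C@H](c1cc(OC)c(OC)c(OC)c1)[C@H](c1ccco1)C | intermediate
10 | 2-[(1R,2R)-2-(furan-2-yl)-1-(3,4,5-trimethoxyphenyl)propyl]propanedioic acid (not isolated) | OC(=O)C(C(=O)O)[C@H](c1cc(OC)c(OC)c(OC)c1)[C@H](c1ccco1)C | intermediate
11 | (3S,4R)-4-(furan-2-yl)-3-(3,4,5-trimethoxyphenyl)pentanoic acid | OC(=O)C[C@H](c1cc(OC)c(OC)c(OC)c1)[C@H](c1ccco1)C | intermediate
12 | methanol | CO | starting material
13 | (2R,5R,9S,10R)-2-methoxy-10-methyl-9-(3,4,5-trimethoxyphenyl)-1,6-dioxaspiro[4.5]dec-3-en-7-one | C1=C[C@@]2(O[C@H]1OC)OC(=O)C[C@H](c1cc(OC)c(OC)c(OC)c1)[C@H]2C | intermediate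
14 | (4S,5R,6R)-6-methoxy-5-methyl-6-[(1Z)-3-oxoprop-1-en-1-yl]-4-(3,4,5-trimethoxyphenyl)oxan-2-one | O=C/C=C\[C@@]1(OC)OC(=O)C[C@H](c2cc(OC)c(OC)c(OC)c2)[C@H]1C | intermediate
15 | (1R,5R,8R,9R)-2-hydroxy-5-methoxy-9-methyl-8-(3,4,5-trimethoxyphenyl)-6-oxabicyclo[3.2.2]non-3-en-7-one (C2 epimers) | C1=C[C@@]2(OC)OC(=O)[C@@H](C1O)[C@H](c1cc(OC)c(OC)c(OC)c1)[C@H]2C | intermediate
16 | (1R,5R,8R,9R)-5-methoxy-9-methyl-8-(3,4,5-trimethoxyphenyl)-6-oxabicyclo[3.2.2]non-3-ene-2,7-dione | C1=C[C@@]2(OC)OC(=O)[C@@H](C1=O)[C@H](c1cc(OC)c(OC)c(OC)c1)[C@H]2C | intermediate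
17 | (1R,5S,8R,9R)-3-iodo-5-methoxy-9-methyl-8-(3,4,5-trimethoxyphenyl)-6-oxabicyclo[3.2.2]non-3-ene-2,7-dione | IC1=C[C@@]2(OC)OC(=O)[C@@H](C1=O)[C@H](c1cc(OC)c(OC)c(OC)c1)[C@H]2C | intermediate
18 | (1R,5S,8R,9R)-5-methoxy-9-methyl-3-(prop-2-en-1-yl)-8-(3,4,5-trimethoxyphenyl)-6-oxabicyclo[3.2.2]non-3-ene-2,7-dione | C=CCC1=C[C@@]2(OC)OC(=O)[C@@H](C1=O)[C@H](c1cc(OC)c(OC)c(OC)c1)[C@H]2C | target

Total step count: 11. Longest linear sequence: 11 steps (1 → 18).

**Steps most likely to fail**

Step 7. The ketal exchange is an equilibrium on several counts. Methanol capture and re-ionisation may leave the configuration needed at the ketal carbon as the minor one, because anomeric stabilisation favours axial methoxy and an equatorial arm; several passes through the acid would then be needed. Methanol can also open the lactone instead of the dihydrofuran, the aldehyde oxygen can close back onto the ketal carbon, and the enal can isomerise from Z to E. Fallback, setting out from 13 and coming back at 14: 13 is hydrolysed with dilute aqueous HCl in acetone at 0 °C, the usual unmasking of a dialkoxydihydrofuran to a cis-enedione, to give (3S,4R,6Z)-4-methyl-5,8-dioxo-3-(3,4,5-trimethoxyphenyl)oct-6-enoic acid F1. Oxalyl chloride with a trace of DMF in CH2Cl2 converts this δ-keto acid into the cyclic pseudo-chloride (4S,5R,6R)-6-chloro-5-methyl-6-[(1Z)-3-oxoprop-1-en-1-yl]-4-(3,4,5-trimethoxyphenyl)oxan-2-one F2, in which chloride should sit axial and the arm equatorial. Insoluble Ag2CO3 with methanol in CH2Cl2 over 4 Å molecular sieves at −20 °C in the dark then replaces chloride with inversion, the Koenigs–Knorr course by which axial ketosidic chlorides give equatorial methyl ketosides. Methoxy ends equatorial and the arm axial, which is 14, so the ketal carbon is set by a stereospecific substitution instead of an equilibrium.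

Step 6. Solvent methanol may capture the furan cation at the substituted α-carbon before the carboxylate does, the electrophilic bromine may attack the trimethoxyphenyl ring, and the carboxylate may be lost by anodic decarboxylation. Fallback, setting out from 11 and coming back at 13: chemical Clauson-Kaas oxidation (Br2, NaHCO3, methanol, −40 °C) gives (3S,4R)-4-(2,5-dimethoxy-2,5-dihydrofuran-2-yl)-3-(3,4,5-trimethoxyphenyl)pentanoic acid F5. Pyridinium p-toluenesulfonate in CH2Cl2 over 4 Å molecular sieves then ionises the ketal carbon and lets the free acid close the spirolactone 13 with loss of methanol.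

Step 8. The amide base may add to the aldehyde faster than it deprotonates the lactone, the enolate may close onto the enal β-carbon (C4) instead of the carbonyl carbon, and the aldolate may revert on warming. Fallback, setting out from 13 and coming back at 15: the spirolactone, which has no aldehyde yet, is brominated next to the lactone carbonyl (LiN(SiMe3)2, Me3SiCl, THF, −78 °C; then N-bromosuccinimide) to 8-bromo-2-methoxy-10-methyl-9-(3,4,5-trimethoxyphenyl)-1,6-dioxaspiro[4.5]dec-3-en-7-one F3. The conditions of step 7 convert it into 3-bromo-6-methoxy-5-methyl-6-[(1Z)-3-oxoprop-1-en-1-yl]-4-(3,4,5-trimethoxyphenyl)oxan-2-one F4. SmI2 in THF at −78 °C then reduces the C–Br bond in the presence of the aldehyde and closes the ring in an intramolecular Reformatsky reaction to 15, with no free base in the flask.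

**Further compounds**
F1 | step 7 | (3S,4R,6Z)-4-methyl-5,8-dioxo-3-(3,4,5-trimethoxyphenyl)oct-6-enoic acid | OC(=O)C[C@H](c1cc(OC)c(OC)c(OC)c1)[C@H](C(=O)/C=C\C=O)C
F2 | step 7 | (4S,5R,6R)-6-chloro-5-methyl-6-[(1Z)-3-oxoprop-1-en-1-yl]-4-(3,4,5-trimethoxyphenyl)oxan-2-one | O=C/C=C\[C@]1(Cl)OC(=O)C[C@H](c2cc(OC)c(OC)c(OC)c2)[C@H]1C
F3 | step 8 | 8-bromo-2-methoxy-10-methyl-9-(3,4,5-trimethoxyphenyl)-1,6-dioxaspiro[4.5]dec-3-en-7-one (other centres as in 13, both bromide epimers) | C1=C[C@@]2(O[C@H]1OC)OC(=O)C(Br)[C@H](c1cc(OC)c(OC)c(OC)c1)[C@H]2C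
F4 | step 8 | 3-bromo-6-methoxy-5-methyl-6-[(1Z)-3-oxoprop-1-en-1-yl]-4-(3,4,5-trimethoxyphenyl)oxan-2-one (other centres as in 14, both bromide epimers) | O=C/C=C\[C@@]1(OC)OC(=O)C(Br)[C@H](c2cc(OC)c(OC)c(OC)c2)[C@H]1C
F5 | step 6 | (3S,4R)-4-(2,5-dimethoxy-2,5-dihydrofuran-2-yl)-3-(3,4,5-trimethoxyphenyl)pentanoic acid (ring acetal epimers) | OC(=O)C[C@H](c1cc(OC)c(OC)c(OC)c1)[C@H](C1(OC)C=CC(OC)O1)C
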